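The target is disconnected at the bond between ring carbon C1 and its carboxyl carbon. C1 is ortho to C6, which carries the chain, so the C2' oxygen and the carboxyl carbon can complete a six-membered ring. CO is therefore inserted between an aryl iodide at C1 and that hydroxyl: one palladium-catalysed carbonylation forges the C1–C(=O) bond and closes the lactone (ring B of an isochroman-1-one), which masks acid and alcohol together. The precursor is (R)-1-(2-iodo-3,5-dimethoxyphenyl)tridecan-2-ol, made from (R)-epichlorohydrin by two copper-catalysed Grignard openings and iodination of a symmetric ring. The two ring oxygens are told apart only after lactonisation, through the hydrogen bond of the 8-hydroxyl to the lactone carbonyl.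

Key step: step 5

Remark: lactone positions follow isochroman-1-one numbering (C1 carbonyl, O2, C3 stereocentre, C4 benzylic CH2). Position 8 is the oxygen-bearing carbon next to the carbonyl-bearing carbon and position 6 the one para to it. Decylmagnesium bromide is taken as a purchased ethereal solution.

Step 1
Reactants: 1 (R)-epichlorohydrin; 2 decylmagnesium bromide
Product: 3 (R)-1-chlorotridecan-2-ol
Conditions: CuI (copper iodide, 5 mol%), THF, −40 °C to −20 °C; then cold 1 M HCl
Reagents that add atoms: none
Why: Copper-catalysed Grignard ring opening (SN2) of the epoxide at its unsubstituted carbon should leave the C–Cl bond and the existing stereocentre untouched, the descriptor staying R because CH2Cl still outranks the new alkyl branch.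

Step 2
Reactants: 3 (R)-1-chlorotridecan-2-ol
Product: 4 (R)-1,2-epoxytridecane
Conditions: NaOH (powdered, 3 equiv), Et2O, rt
Reagents that add atoms: none
Why: Intramolecular Williamson etherification (SN2 displacement of chloride by the alkoxide) should close the oxirane without touching the C2–O bond, so the R centre of 1 is carried into 4.

Step 3
Reactants: 5 1-bromo-3,5-dimethoxybenzene; 4 (R)-1,2-epoxytridecane
Product: 7 (R)-1-(3,5-dimethoxyphenyl)tridecan-2-ol, via 3,5-dimethoxyphenylmagnesium bromide 6 (not isolated)
Conditions: 5 (1.3 equiv), Mg, I2 (cat.), THF, 50 °C; then CuI (10 mol%), 4, −30 °C to 0 °C; then cold 1 M HCl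
Reagents that add atoms: none
Why: Copper-catalysed aryl Grignard opening of a terminal epoxide proceeds by SN2 attack at the unsubstituted CH2, so the chain-to-ring C–C bond should form while the C2–O bond and its R configuration are retained.

Step 4
Reactants: 7 (R)-1-(3,5-dimethoxyphenyl)tridecan-2-ol
Product: 8 (R)-1-(2-iodo-3,5-dimethoxyphenyl)tridecan-2-ol
Conditions: NIS (1.05 equiv), MeCN, 0 °C to rt, dark
Reagents that add atoms: N-iodosuccinimide, O=C1CCC(=O)N1I
Why: Electrophilic aromatic iodination should occur ortho to the chain, at one of two equivalent positions each activated ortho/para by both methoxy groups (the site between the two methoxy groups is more hindered), and the neutral conditions leave the secondary alcohol alone.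

Step 5
Reactants: 8 (R)-1-(2-iodo-3,5-dimethoxyphenyl)tridecan-2-ol; 9 carbon monoxide
Product: 10 (R)-6,8-dimethoxy-3-undecylisochroman-1-one
Conditions: Pd(OAc)2 (5 mol%), Xantphos (6 mol%), Et3N (3 equiv), CO (1 atm), toluene, 100 °C
Reagents that add atoms: none
Why: Zerovalent palladium, formed in the flask from Pd(OAc)2 and Xantphos, should add oxidatively into the C–I bond of 8, CO should insert into the aryl–palladium bond to give a divalent acylpalladium species, and the C2' hydroxyl, deprotonated with the help of Et3N, should attack the acyl carbon to release lactone 10 and return zerovalent palladium. The closest known reaction type is the palladium-catalysed carbonylative lactonisation (intramolecular alkoxycarbonylation) of ortho-halo aryl alkanols to phthalides and isochroman-1-ones. The six-membered lactone ring (ring B: C1, O2, C3, C4, C4a, C8a) closes in a 6-exo-trig mode at the acyl carbon. No stereocentre is created, and C3 keeps its R configuration because its C–O bond is never broken. The step needs chemoselectivity for intramolecular acyl capture over intermolecular esterification, reductive loss of iodine and alcohol oxidation by β-hydride elimination; this is secured by the ortho placement of the hydroxyalkyl arm, the wide-bite-angle ligand that favours acyl transfer and the CO atmosphere, while the equivalence of the two ring positions ortho to the chain guarantees that the iodide already sits on the correct carbon.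

Step 6
Reactants: 10 (R)-6,8-dimethoxy-3-undecylisochroman-1-one
Product: 11 (R)-6,8-dihydroxy-3-undecylisochroman-1-one
Conditions: BBr3 (5 equiv), CH2Cl2, −78 °C to rt; then H2O, 0 °C
Reagents that add atoms: none
Why: Lewis-acid cleavage of aryl methyl ethers (BBr3 demethylation) should free both phenols, while the lactone, whose alkyl C–O bond is secondary and unactivated, should be retained.

Step 7
Reactants: 11 (R)-6,8-dihydroxy-3-undecylisochroman-1-one
Product: 12 (R)-6-(benzyloxy)-8-hydroxy-3-undecylisochroman-1-one
Conditions: BnBr (1.05 equiv), K2CO3 (1.1 equiv), acetone, rt to 40 °C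
Reagents that add atoms: benzyl bromide, BrCc1ccccc1
Why: Williamson etherification with limiting weak base should alkylate only the more acidic, non-chelated 6-hydroxyl, because the 8-hydroxyl is tied up in a hydrogen bond to the lactone carbonyl.

Step 8
Reactants: 12 (R)-6-(benzyloxy)-8-hydroxy-3-undecylisochroman-1-one
Product: 13 (R)-6-(benzyloxy)-8-methoxy-3-undecylisochroman-1-one
Conditions: MeI (5 equiv), K2CO3 (3 equiv), DMF, 50 °C
Reagents that add atoms: iodomethane, CI
Why: Williamson methylation under more forcing conditions should alkylate the remaining chelated phenol, the only acidic site left, since the lactone has no enolisable hydrogen.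

Step 9
Reactants: 13 (R)-6-(benzyloxy)-8-methoxy-3-undecylisochroman-1-one
Product: 15 benzyl (R)-4-(benzyloxy)-2-(2-hydroxytridecyl)-6-methoxybenzoate, via potassium (R)-4-(benzyloxy)-2-(2-hydroxytridecyl)-6-methoxybenzoate 14 (not isolated)
Conditions: KOH (1.2 equiv), MeOH/H2O, 65 °C; evaporate, toluene azeotrope; then BnBr (1.5 equiv), DMF, 0 °C to rt; product used at once
Reagents that add atoms: potassium hydroxide, [K+].[OH-]; benzyl bromide, BrCc1ccccc1
Why: Lactone saponification by acyl–oxygen cleavage (C3–O bond and R configuration untouched) followed by SN2 O-alkylation of the carboxylate, which is far more nucleophilic than the secondary hydroxyl, should give the open benzyl ester, whose doubly ortho-substituted carbonyl is slow to re-close.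

Step 10
Reactants: 15 benzyl (R)-4-(benzyloxy)-2-(2-hydroxytridecyl)-6-methoxybenzoate
Product: 16 benzyl (R)-2-(2-acetoxytridecyl)-4-(benzyloxy)-6-methoxybenzoate
Conditions: Ac2O (3 equiv), pyridine, DMAP (10 mol%), CH2Cl2, 0 °C to rt
Reagents that add atoms: acetic anhydride, CC(=O)OC(C)=O
Why: DMAP-catalysed acylation (nucleophilic catalysis) should esterify the only free hydroxyl with retention, since the C–O bond at the stereocentre is not broken.

Step 11
Reactants: 16 benzyl (R)-2-(2-acetoxytridecyl)-4-(benzyloxy)-6-methoxybenzoate
Product: 17 (R)-2-(2-acetoxytridecyl)-4-hydroxy-6-methoxybenzoic acid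
Conditions: H2 (1 atm), Pd/C (10% Pd on carbon), EtOAc, rt
Reagents that add atoms: none
Why: Catalytic hydrogenolysis should cleave the benzyl ester and the benzyl aryl ether in one operation, while the non-benzylic secondary acetate, the methyl ether and the arene are inert under these neutral conditions.

Compound list

1 | (R)-epichlorohydrin, (R)-2-(chloromethyl)oxirane | ClC[C@H]1CO1 | starting material
2 | decylmagnesium bromide | CCCCCCCCCC[Mg]Br | starting material
3 | (R)-1-chlorotridecan-2-ol | ClC[C@H](O)CCCCCCCCCCC | intermediate
4 | (R)-1,2-epoxytridecane, (R)-2-undecyloxirane | CCCCCCCCCCC[C@@H]1CO1 | intermediate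
5 | 1-bromo-3,5-dimethoxybenzene | COc1cc(Br)cc(OC)c1 | starting material
6 | 3,5-dimethoxyphenylmagnesium bromide (formed in the flask, not isolated) | COc1cc([Mg]Br)cc(OC)c1 | intermediate
7 | (R)-1-(3,5-dimethoxyphenyl)tridecan-2-ol | CCCCCCCCCCC[C@@H](O)Cc1cc(OC)cc(OC)c1 | intermediate
8 | (R)-1-(2-iodo-3,5-dimethoxyphenyl)tridecan-2-ol | CCCCCCCCCCC[C@@H](O)Cc1cc(OC)cc(OC)c1I | intermediate
9 | carbon monoxide | [C-]#[O+] | starting material
10 | (R)-6,8-dimethoxy-3-undecylisochroman-1-one | CCCCCCCCCCC[C@@H]1Cc2cc(OC)cc(OC)c2C(=O)O1 | intermediate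
11 | (R)-6,8-dihydroxy-3-undecylisochroman-1-one | CCCCCCCCCCC[C@@H]1Cc2cc(O)cc(O)c2C(=O)O1 | intermediate
12 | (R)-6-(benzyloxy)-8-hydroxy-3-undecylisochroman-1-one | CCCCCCCCCCC[C@@H]1Cc2cc(OCc3ccccc3)cc(O)c2C(=O)O1 | intermediate
13 | (R)-6-(benzyloxy)-8-methoxy-3-undecylisochroman-1-one | CCCCCCCCCCC[C@@H]1Cc2cc(OCc3ccccc3)cc(OC)c2C(=O)O1 | intermediate
14 | potassium (R)-4-(benzyloxy)-2-(2-hydroxytridecyl)-6-methoxybenzoate (formed in the flask, not isolated) | CCCCCCCCCCC[C@@H](O)Cc1cc(OCc2ccccc2)cc(OC)c1C(=O)[O-].[K+] | intermediate
15 | benzyl (R)-4-(benzyloxy)-2-(2-hydroxytridecyl)-6-methoxybenzoate | CCCCCCCCCCC[C@@H](O)Cc1cc(OCc2ccccc2)cc(OC)c1C(=O)OCc1ccccc1 | intermediate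
16 | benzyl (R)-2-(2-acetoxytridecyl)-4-(benzyloxy)-6-methoxybenzoate | CCCCCCCCCCC[C@@H](OC(C)=O)Cc1cc(OCc2ccccc2)cc(OC)c1C(=O)OCc1ccccc1 | intermediate
17 | (R)-2-(2-acetoxytridecyl)-4-hydroxy-6-methoxybenzoic acid | CCCCCCCCCCC[C@H](Cc1cc(O)cc(OC)c1C(=O)O)OC(C)=O | target

Total step count: 11

Longest linear sequence: 11 steps (steps 1 to 11, from compound 1; compound 5 enters at step 3 and compound 9 at step 5).

Steps most likely to fail

Step 5 (key step). Oxidative addition into the electron-rich C–I bond, which is flanked by two ortho substituents, may be slow. Reductive loss of iodine, or capture of the acylpalladium by the hydroxyl of a second molecule (chain growth to oligoesters), could then compete with ring closure. The fallback sets out from 8 and replaces catalytic carbonylation by carboxylation of an organolithium. n-BuLi (2.2 equiv) in THF at −78 °C should deprotonate the hydroxyl and exchange iodine for lithium. Quenching the aryllithium with dry CO2 and acidifying should give (R)-2-(2-hydroxytridecyl)-4,6-dimethoxybenzoic acid F1. Warming with TsOH (cat.) in toluene should lactonise it, and the fallback comes back to the route at 10.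

Step 9. The liberated C2' hydroxyl may re-attack the carboxyl carbon during carboxylate alkylation or isolation, so that the lactone is regenerated and the open benzyl ester is not obtained. The fallback sets out from 13 and builds the carboxyl group only after the hydroxyl is acetylated.
- LiAlH4 in THF should reduce the lactone to the diol (R)-1-[5-(benzyloxy)-2-(hydroxymethyl)-3-methoxyphenyl]tridecan-2-ol F2.
- TBSCl and imidazole in CH2Cl2 should silylate only the primary benzylic hydroxyl, giving (R)-1-[5-(benzyloxy)-2-{[(tert-butyldimethylsilyl)oxy]methyl}-3-methoxyphenyl]tridecan-2-ol F3.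
- Ac2O, pyridine and DMAP should give (R)-1-[5-(benzyloxy)-2-{[(tert-butyldimethylsilyl)oxy]methyl}-3-methoxyphenyl]tridecan-2-yl acetate F4.
- HF·pyridine in THF should remove the silyl group to give (R)-1-[5-(benzyloxy)-2-(hydroxymethyl)-3-methoxyphenyl]tridecan-2-yl acetate F5.
- MnO2 in CH2Cl2 should oxidise the benzylic alcohol to (R)-1-[5-(benzyloxy)-2-formyl-3-methoxyphenyl]tridecan-2-yl acetate F6.
- Pinnick oxidation (NaClO2, NaH2PO4, 2-methyl-2-butene, t-BuOH/H2O) should give (R)-2-(2-acetoxytridecyl)-4-(benzyloxy)-6-methoxybenzoic acid F7.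
- Hydrogenolysis (H2, Pd/C, EtOAc) should remove the benzyl ether, and the fallback comes back to the route at the target 17.

Step 7. Site selectivity in the phenol alkylation may be lost, with the hydrogen-bonded 8-hydroxyl alkylated alongside the 6-hydroxyl or starting diol left behind. The fallback sets out from 11 and replaces selective protection by selective deprotection. Exhaustive benzylation (BnBr 2.5 equiv, K2CO3, DMF, 60 °C) should give (R)-6,8-bis(benzyloxy)-3-undecylisochroman-1-one F8. BCl3 (1.1 equiv, CH2Cl2, −78 °C) should then cleave only the benzyl ether whose oxygen chelates boron together with the lactone carbonyl, and the fallback comes back to the route at 12.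

Further compounds

F1 | step 5 | (R)-2-(2-hydroxytridecyl)-4,6-dimethoxybenzoic acid | CCCCCCCCCCC[C@@H](O)Cc1cc(OC)cc(OC)c1C(=O)O
F2 | step 9 | (R)-1-[5-(benzyloxy)-2-(hydroxymethyl)-3-methoxyphenyl]tridecan-2-ol | CCCCCCCCCCC[C@@H](O)Cc1cc(OCc2ccccc2)cc(OC)c1CO
F3 | step 9 | (R)-1-[5-(benzyloxy)-2-{[(tert-butyldimethylsilyl)oxy]methyl}-3-methoxyphenyl]tridecan-2-ol | CCCCCCCCCCC[C@@H](O)Cc1cc(OCc2ccccc2)cc(OC)c1CO[Si](C)(C)C(C)(C)C
F4 | step 9 | (R)-1-[5-(benzyloxy)-2-{[(tert-butyldimethylsilyl)oxy]methyl}-3-methoxyphenyl]tridecan-2-yl acetate | CCCCCCCCCCC[C@@H](OC(C)=O)Cc1cc(OCc2ccccc2)cc(OC)c1CO[Si](C)(C)C(C)(C)C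
F5 | step 9 | (R)-1-[5-(benzyloxy)-2-(hydroxymethyl)-3-methoxyphenyl]tridecan-2-yl acetate | CCCCCCCCCCC[C@@H](OC(C)=O)Cc1cc(OCc2ccccc2)cc(OC)c1CO
F6 | step 9 | (R)-1-[5-(benzyloxy)-2-formyl-3-methoxyphenyl]tridecan-2-yl acetate | CCCCCCCCCCC[C@@H](OC(C)=O)Cc1cc(OCc2ccccc2)cc(OC)c1C=O
F7 | step 9 | (R)-2-(2-acetoxytridecyl)-4-(benzyloxy)-6-methoxybenzoic acid | CCCCCCCCCCC[C@@H](OC(C)=O)Cc1cc(OCc2ccccc2)cc(OC)c1C(=O)O
F8 | step 7 | (R)-6,8-bis(benzyloxy)-3-undecylisochroman-1-one | CCCCCCCCCCC[C@@H]1Cc2cc(OCc3ccccc3)cc(OCc3ccccc3)c2C(=O)O1
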